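**Retrosynthetic overview**
1. The side chain is joined at the cyclopentane by anti opening of a spiro cyclopentene oxide with a (2Z,4E)-trienyllithium, itself built from but-2-yne-1,4-diol, methallyl alcohol and prenyl bromide by Horner–Wadsworth–Emmons olefination.
2. The enal comes from Babler–Dauben transposition of a tertiary isopropenyl carbinol, made by SeO2 hydroxylation next to the carvone isopropenyl group.
3. Ring B (five-membered, formed second): a Wittig–Claisen sequence turns the carvone carbonyl carbon into the quaternary spiro carbon (CHO + allyl), rhodium hydroacylation closes the cyclopentanone, and enol triflate reduction gives the cyclopentene.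
4. Ring A (six-membered, present from the start) is (S)-carvone; its side chain comes from enolate alkylation and its tertiary alcohol from enone epoxidation followed by hydride opening.
5. Ring order: ring A is bought, ring B is closed in step 6; all five stereocentres are relayed from the single carvone stereocentre, which is erased in step 21.

Assumption: compounds 1, 2, 6, 18, 19 and 24 and all unnumbered reagents are purchasable; enol ether 9 is an E/Z mixture and the ring A carbinol carbon made in step 11 is an epimer mixture (both erased later), so these two elements are left open in the SMILES.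

Step 1
Reactants: 1 (S)-(+)-carvone; 2 tert-butyl(3-iodopropoxy)dimethylsilane
Product: 4 (5S,6R)-6-[3-(tert-butyldimethylsilyloxy)propyl]-2-methyl-5-(prop-1-en-2-yl)cyclohex-2-en-1-one, via lithium dienolate 3 (not isolated)
Conditions: LiN(iPr)2, THF, −78 °C; then 2, DMPU, −78 → 0 °C
Reagents that add atoms: none
Why: Kinetic deprotonation at the alpha-prime carbon gives the cross-conjugated dienolate, whose SN2 enolate alkylation occurs on the face opposite the neighbouring isopropenyl group and so sets the side-chain stereocentre trans to it.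

Step 2
Reactants: 4 alkylated carvone
Product: 5 epoxy ketone (oxirane oxygen trans to isopropenyl and cis to the side chain)
Conditions: 30% H2O2, NaOH (cat.), MeOH, 0 °C
Reagents that add atoms: hydrogen peroxide (OO)
Why: Weitz–Scheffer nucleophilic epoxidation, in which hydroperoxide adds to the enone beta-carbon anti to the isopropenyl group, places the oxirane oxygen (the later tertiary hydroxyl) cis to the side chain while the basic medium keeps the alpha-prime centre in its more stable trans arrangement.

Step 3
Reactants: 6 allyl chloromethyl ether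
Product: 7 (allyloxymethyl)triphenylphosphonium chloride
Conditions: PPh3, toluene, 25 → 50 °C
Reagents that add atoms: triphenylphosphine (c1ccc(cc1)P(c1ccccc1)c1ccccc1)
Why: SN2 quaternisation of the phosphine by the reactive alpha-chloro ether gives the Wittig salt.

Step 4
Reactants: 5 epoxy ketone; 7 phosphonium salt
Product: 9 allyl enol ether of 5 (E/Z mixture), via ylide 8 (not isolated)
Conditions: 7, KOtBu, THF, 0 °C; then 5, 0 → 65 °C
Reagents that add atoms: none
Why: Wittig olefination with the non-stabilised alkoxymethylidene ylide converts the inductively activated epoxy-ketone carbonyl into an allyl enol ether without touching a stereocentre, the enol ether geometry being irrelevant.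

Step 5
Reactants: 9 allyl enol ether
Product: 10 quaternary aldehyde (formyl cis to oxirane oxygen and side chain; allyl trans)
Conditions: xylene, trace Et3N, 140 °C
Reagents that add atoms: none
Why: Thermal Claisen rearrangement ([3,3]-sigmatropic shift) delivers the allyl group to the former carbonyl carbon from the face opposite the adjacent oxirane oxygen and the side chain, creating the quaternary future spiro centre.

Step 6
Reactants: 10 quaternary aldehyde
Product: 11 spiro cyclopentanone
Conditions: [Rh(dppe)]2(BF4)2 (3 mol %), CH2Cl2, 25 °C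
Reagents that add atoms: none
Why: Cationic-rhodium-catalysed intramolecular hydroacylation of the alpha-quaternary 4-pentenal adds the acyl C–H across the terminal alkene and closes ring B without affecting existing stereocentres.

Step 7
Reactants: 11 spiro cyclopentanone
Product: 13 enol triflate, via potassium enolate 12 (not isolated)
Conditions: KN(SiMe3)2, THF, −78 °C; then PhNTf2, −78 → 0 °C
Reagents that add atoms: N-phenylbis(trifluoromethanesulfonimide) (O=S(=O)(N(c1ccccc1)S(=O)(=O)C(F)(F)F)C(F)(F)F)
Why: The ketone can enolise only toward its single alpha-methylene, so O-sulfonylation of the enolate gives one enol triflate regiospecifically.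

Step 8
Reactants: 13 enol triflate
Product: 14 spiro cyclopentene (double bond next to the spiro carbon)
Conditions: Pd(OAc)2 (5 mol %), PPh3, HCO2H, Bu3N, DMF, 60 °C
Reagents that add atoms: none
Why: Palladium-catalysed formate reduction of the enol triflate (oxidative addition, decarboxylation of formate, reductive elimination) replaces the triflate by hydrogen and leaves the oxirane untouched.

Step 9
Reactants: 14 spiro cyclopentene
Product: 15 10-[3-(tert-butyldimethylsilyloxy)propyl]-6-methyl-9-(prop-1-en-2-yl)spiro[4.5]dec-1-en-6-ol (6-OH and side chain both cis to C1)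
Conditions: LiBEt3H, THF, 0 → 25 °C; H2O
Reagents that add atoms: none
Why: SN2 hydride opening of the trisubstituted epoxide by LiBEt3H occurs at the less substituted carbon and unveils the tertiary alcohol whose configuration was fixed in step 2.

Step 10
Reactants: 15 tertiary alcohol
Product: 16 cyclopentene oxide (oxirane oxygen syn to the tertiary hydroxyl)
Conditions: VO(acac)2 (5 mol %), t-BuOOH, CH2Cl2, 25 °C
Reagents that add atoms: tert-butyl hydroperoxide (CC(C)(C)OO)
Why: Hydroxyl-directed epoxidation delivers oxygen from the vanadium alkoxide of the homoallylic tertiary alcohol to the cyclopentene face it flanks (also the less hindered one), while the undirected isopropenyl group is inert.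

Step 11
Reactants: 16 cyclopentene oxide
Product: 17 tertiary isopropenyl carbinol of ring A (epimer mixture at the new carbinol)
Conditions: SeO2 (0.3 equiv), t-BuOOH, CH2Cl2, 25 °C
Reagents that add atoms: selenium dioxide (O=[Se]=O), tert-butyl hydroperoxide (CC(C)(C)OO)
Why: Selenium dioxide allylic oxidation (ene reaction at the terminal methylene then [2,3]-sigmatropic shift) hydroxylates the tertiary ring C–H next to the only remaining alkene, and the new centre is inconsequential because it becomes sp2 in step 21.

Step 12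
Reactants: 18 2-methylprop-2-en-1-ol; 19 prenyl bromide
Product: 21 6-methyl-2-methylidenehept-5-en-1-ol, via dilithio dianion 20 (not isolated)
Conditions: n-BuLi (2.1 equiv), TMEDA, Et2O, 0 → 25 °C; then 19, −78 → 0 °C; H2O
Reagents that add atoms: none
Why: Double deprotonation gives the allylic C,O-dianion, which undergoes SN2 C-alkylation by the primary allylic bromide.

Step 13
Reactants: 21 allylic alcohol
Product: 22 2-(bromomethyl)-6-methylhepta-1,5-diene
Conditions: CBr4, PPh3, CH2Cl2, 0 °C
Reagents that add atoms: carbon tetrabromide (BrC(Br)(Br)Br)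
Why: The Appel reaction converts the primary allylic alcohol into the bromide under neutral conditions, and allylic transposition would give the same compound.

Step 14
Reactants: 22 allylic bromide
Product: 23 diethyl (6-methyl-2-methylidenehept-5-en-1-yl)phosphonate
Conditions: P(OEt)3, neat, 130 °C
Reagents that add atoms: triethyl phosphite (CCOP(OCC)OCC)
Why: Michaelis–Arbuzov reaction of the reactive allylic bromide gives the allylic phosphonate.

Step 15
Reactants: 24 but-2-yne-1,4-diol
Product: 25 4-(tert-butyldimethylsilyloxy)but-2-yn-1-ol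
Conditions: t-BuMe2SiCl, imidazole, THF, 0 °C (24 in threefold excess)
Reagents that add atoms: tert-butyldimethylsilyl chloride (CC(C)(C)[Si](C)(C)Cl)
Why: Statistical monosilylation of the symmetrical diol used in excess gives the mono-ether.

Step 16
Reactants: 25 mono-protected butynediol
Product: 27 (Z)-4-(tert-butyldimethylsilyloxy)-3-iodobut-2-en-1-ol, via alkenylaluminate 26 (not isolated)
Conditions: NaAlH2(OCH2CH2OMe)2, THF, 0 → 25 °C; then I2, −78 °C; aqueous work-up
Reagents that add atoms: iodine (II)
Why: Hydroxyl-directed trans-hydroalumination of the propargylic alcohol puts aluminium on the distal alkyne carbon in a five-membered chelate, and iodinolysis with retention gives the vinyl iodide with iodine cis to the CH2OH-bearing carbon.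

Step 17
Reactants: 27 iodo allylic alcohol
Product: 28 (Z)-4-(tert-butyldimethylsilyloxy)-3-iodobut-2-enal
Conditions: MnO2, CH2Cl2, 25 °C
Reagents that add atoms: none
Why: Selective allylic oxidation with MnO2 gives the enal without isomerising the double bond.

Step 18
Reactants: 23 allylic phosphonate; 28 iodo enal
Product: 30 tert-butyl{[(2Z,4E)-2-iodo-10-methyl-6-methylideneundeca-2,4,9-trien-1-yl]oxy}dimethylsilane, via lithiated phosphonate 29 (not isolated)
Conditions: 23, LiN(SiMe3)2, THF, −78 °C; then 28, −78 → 0 °C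
Reagents that add atoms: none
Why: Horner–Wadsworth–Emmons olefination of the enal by the alpha-lithiated allylic phosphonate forms the new disubstituted double bond with E selectivity and leaves the vinyl iodide geometry intact.

Step 19
Reactants: 17 epoxy diol; 30 trienyl iodide
Product: 33 spirocyclic triol carrying the full side chain, via trienyllithium 31 (not isolated), via dilithium dialkoxide 32 (not isolated)
Conditions: 30, t-BuLi (2 equiv), Et2O, −78 °C; 17, n-BuLi (2 equiv), THF, −78 °C; mix, BF3·OEt2, −78 °C; H2O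
Reagents that add atoms: none
Why: Iodine–lithium exchange gives the alkenyllithium with retention, and its BF3-promoted SN2 epoxide opening at the less hindered carbon remote from the spiro centre proceeds with inversion, giving the trans-2-alkenylcyclopentanol with both new ring stereocentres as in the target.

Step 20
Reactants: 33 triol
Product: 34 triethylsilyl ether of the secondary alcohol
Conditions: Et3SiCl, imidazole, DMAP (cat.), CH2Cl2, 0 °C
Reagents that add atoms: chlorotriethylsilane (CC[Si](Cl)(CC)CC)
Why: Silylation is selective for the secondary hydroxyl over the two tertiary ones and protects it from the chromium oxidant of the next step.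

Step 21
Reactants: 34 protected tertiary allylic alcohol
Product: 35 fully silylated (Z)-enal
Conditions: [C5H5NH][CrO3Cl] (pyridinium chlorochromate), CH2Cl2, 25 °C
Reagents that add atoms: pyridinium chlorochromate ([O-][Cr](=O)(=O)Cl.c1cc[nH+]cc1)
Why: In the Babler–Dauben oxidative transposition the tertiary allylic chromate ester undergoes a [3,3]-sigmatropic shift and oxidation to the tetrasubstituted enal, in which the methyl group takes the less crowded position beside the ring CH2 so that the formyl group is cis to the side-chain-bearing carbon (Z), any E isomer being removed by chromatography.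

Step 22
Reactants: 35 silylated enal
Product: 36 target CNP0246965.1
Conditions: Bu4NF, AcOH, THF, 0 → 25 °C
Reagents that add atoms: none
Why: Fluoride-mediated desilylation, buffered with acetic acid to spare the enal and the trienyl allylic alcohol, removes the triethylsilyl and both tert-butyldimethylsilyl groups.

**Compound list**
1 | (S)-(+)-carvone, (5S)-2-methyl-5-(prop-1-en-2-yl)cyclohex-2-en-1-one | CC1=CC[C@@H](CC1=O)C(C)=C | starting material
2 | tert-butyl(3-iodopropoxy)dimethylsilane | CC(C)(C)[Si](C)(C)OCCCI | starting material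
3 | lithium cross-conjugated dienolate of 1 (enolised toward C6) | CC1=CC[C@@H](C=C1O[Li])C(C)=C | intermediate
4 | (5S,6R)-6-[3-(tert-butyldimethylsilyloxy)propyl]-2-methyl-5-(prop-1-en-2-yl)cyclohex-2-en-1-one (side chain trans to isopropenyl) | O=C1C(C)=CC[C@H](C(C)=C)[C@H]1CCCO[Si](C)(C)C(C)(C)C | intermediate
5 | 3-[3-(tert-butyldimethylsilyloxy)propyl]-1-methyl-4-(prop-1-en-2-yl)-7-oxabicyclo[4.1.0]heptan-2-one; oxirane O trans to isopropenyl, cis to side chain | O=C1[C@@]2(C)O[C@H]2C[C@H](C(C)=C)[C@H]1CCCO[Si](C)(C)C(C)(C)C | intermediate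
6 | allyl chloromethyl ether, 3-(chloromethoxy)prop-1-ene | C=CCOCCl | starting material
7 | (allyloxymethyl)triphenylphosphonium chloride | C=CCOC[P+](c1ccccc1)(c1ccccc1)c1ccccc1.[Cl-] | intermediate
8 | (allyloxymethylidene)triphenylphosphorane | C=CCOC=P(c1ccccc1)(c1ccccc1)c1ccccc1 | intermediate
9 | 2-[(allyloxy)methylidene] analogue of 5 (allyl enol ether, E/Z mixture) | C=CCOC=C1[C@@]2(C)O[C@H]2C[C@H](C(C)=C)[C@H]1CCCO[Si](C)(C)C(C)(C)C | intermediate
10 | 2-allyl-3-[3-(tert-butyldimethylsilyloxy)propyl]-1-methyl-4-(prop-1-en-2-yl)-7-oxabicyclo[4.1.0]heptane-2-carbaldehyde; formyl cis to oxirane O and side chain | O=C[C@@]1(CC=C)[C@@]2(C)O[C@H]2C[C@H](C(C)=C)[C@H]1CCCO[Si](C)(C)C(C)(C)C | intermediate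
11 | 3'-[3-(tert-butyldimethylsilyloxy)propyl]-1'-methyl-4'-(prop-1-en-2-yl)spiro[cyclopentane-1,2'-[7]oxabicyclo[4.1.0]heptan]-2-one; carbonyl carbon cis to oxirane O and side chain | O=C1CCC[C@@]12[C@@]3(C)O[C@H]3C[C@H](C(C)=C)[C@H]2CCCO[Si](C)(C)C(C)(C)C | intermediate
12 | potassium enolate of 11 | [K]OC1=CCC[C@@]12[C@@]3(C)O[C@H]3C[C@H](C(C)=C)[C@H]2CCCO[Si](C)(C)C(C)(C)C | intermediate
13 | enol triflate of 11 (cyclopent-2-en-2-yl trifluoromethanesulfonate) | FC(F)(F)S(=O)(=O)OC1=CCC[C@@]12[C@@]3(C)O[C@H]3C[C@H](C(C)=C)[C@H]2CCCO[Si](C)(C)C(C)(C)C | intermediate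
14 | 3'-[3-(tert-butyldimethylsilyloxy)propyl]-1'-methyl-4'-(prop-1-en-2-yl)spiro[cyclopent-2-ene-1,2'-[7]oxabicyclo[4.1.0]heptane] | C1=CCC[C@@]12[C@@]3(C)O[C@H]3C[C@H](C(C)=C)[C@H]2CCCO[Si](C)(C)C(C)(C)C | intermediate
15 | 10-[3-(tert-butyldimethylsilyloxy)propyl]-6-methyl-9-(prop-1-en-2-yl)spiro[4.5]dec-1-en-6-ol; 6-OH and side chain cis to C1, isopropenyl trans to side chain | C1=CCC[C@@]12[C@@](C)(O)CC[C@H](C(C)=C)[C@H]2CCCO[Si](C)(C)C(C)(C)C | intermediate
16 | 1,2-epoxide of 15; oxirane O on the cyclopentane face turned toward C6 (syn to the tertiary OH) | [C@H]12O[C@H]1CC[C@@]23[C@@](C)(O)CC[C@H](C(C)=C)[C@H]3CCCO[Si](C)(C)C(C)(C)C | intermediate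
17 | 9-hydroxy derivative of 16 (tertiary isopropenyl carbinol, epimer mixture at C9) | [C@H]12O[C@H]1CC[C@@]23[C@@](C)(O)CCC(O)(C(C)=C)[C@H]3CCCO[Si](C)(C)C(C)(C)C | intermediate
18 | 2-methylprop-2-en-1-ol (methallyl alcohol) | CC(=C)CO | starting material
19 | 1-bromo-3-methylbut-2-ene (prenyl bromide) | CC(C)=CCBr | starting material
20 | dilithio C,O-dianion of 18 | [Li]CC(=C)CO[Li] | intermediate
21 | 6-methyl-2-methylidenehept-5-en-1-ol | OCC(=C)CCC=C(C)C | intermediate
22 | 2-(bromomethyl)-6-methylhepta-1,5-diene | BrCC(=C)CCC=C(C)C | intermediate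
23 | diethyl (6-methyl-2-methylidenehept-5-en-1-yl)phosphonate | CCOP(=O)(OCC)CC(=C)CCC=C(C)C | intermediate
24 | but-2-yne-1,4-diol | OCC#CCO | starting material
25 | 4-(tert-butyldimethylsilyloxy)but-2-yn-1-ol | OCC#CCO[Si](C)(C)C(C)(C)C | intermediate
26 | cyclic sodium alkenylaluminate from 25 (Al on the carbon bearing CH2OSi) | [Na+].COCCO[Al-]1(OCCOC)OCC=C1CO[Si](C)(C)C(C)(C)C | intermediate
27 | (Z)-4-(tert-butyldimethylsilyloxy)-3-iodobut-2-en-1-ol | OC/C=C(/CO[Si](C)(C)C(C)(C)C)I | intermediate
28 | (Z)-4-(tert-butyldimethylsilyloxy)-3-iodobut-2-enal | O=C/C=C(/CO[Si](C)(C)C(C)(C)C)I | intermediate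
29 | alpha-lithiated phosphonate 23 | [Li]C(P(=O)(OCC)OCC)C(=C)CCC=C(C)C | intermediate
30 | tert-butyl{[(2Z,4E)-2-iodo-10-methyl-6-methylideneundeca-2,4,9-trien-1-yl]oxy}dimethylsilane | C=C(/C=C/C=C(/CO[Si](C)(C)C(C)(C)C)I)CCC=C(C)C | intermediate
31 | trienyllithium from 30 (lithium in place of iodine, geometry retained) | C=C(/C=C/C=C(/CO[Si](C)(C)C(C)(C)C)[Li])CCC=C(C)C | intermediate
32 | dilithium dialkoxide of 17 | [C@H]12O[C@H]1CC[C@@]23[C@@](C)(O[Li])CCC(O[Li])(C(C)=C)[C@H]3CCCO[Si](C)(C)C(C)(C)C | intermediate
33 | 2-[(2E,4E)-1-(tert-butyldimethylsilyloxy)-10-methyl-6-methylideneundeca-2,4,9-trien-2-yl]-10-[3-(tert-butyldimethylsilyloxy)propyl]-6-methyl-9-(prop-1-en-2-yl)spiro[4.5]decane-1,6,9-triol; C1, C2, C5, C6, C10 as in 36, C9 epimer mixture | C=C(/C=C/C=C(/CO[Si](C)(C)C(C)(C)C)[C@@H]1CC[C@]2([C@H](CCCO[Si](C)(C)C(C)(C)C)C(O)(C(C)=C)CC[C@]2(C)O)[C@H]1O)CCC=C(C)C | intermediate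
34 | 1-O-triethylsilyl ether of 33 | C=C(/C=C/C=C(/CO[Si](C)(C)C(C)(C)C)[C@@H]1CC[C@]2([C@H](CCCO[Si](C)(C)C(C)(C)C)C(O)(C(C)=C)CC[C@]2(C)O)[C@H]1O[Si](CC)(CC)CC)CCC=C(C)C | intermediate
35 | 1-O-triethylsilyl, bis-O-tert-butyldimethylsilyl ether of 36 ((Z)-enal in place) | C=C(/C=C/C=C(/CO[Si](C)(C)C(C)(C)C)[C@@H]1CC[C@]2([C@H](CCCO[Si](C)(C)C(C)(C)C)/C(=C(/C)C=O)CC[C@]2(C)O)[C@H]1O[Si](CC)(CC)CC)CCC=C(C)C | intermediate
36 | (2Z)-2-[(1S,2S,5S,6S,10R)-1,6-dihydroxy-2-[(2E,4E)-1-hydroxy-10-methyl-6-methylideneundeca-2,4,9-trien-2-yl]-10-(3-hydroxypropyl)-6-methylspiro[4.5]decan-9-ylidene]propanal | C=C(/C=C/C=C(/CO)[C@@H]1CC[C@]2([C@H](CCCO)/C(=C(/C)C=O)CC[C@]2(C)O)[C@H]1O)CCC=C(C)C | target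

**Totals**
Total step count: 22. Longest linear sequence: 14 steps from (S)-carvone (steps 1, 2, 4–11, 19–22).

**Three steps most likely to fail, with fallbacks**

Step 4 is a Wittig olefination of a hindered, enolisable epoxy ketone, and its product 9 is an acid-labile donor-substituted vinyl oxirane that must survive step 5. The fallback sets out from 4 and postpones the oxirane. Ylide 8 olefinates the less hindered enone carbonyl of 4 to give the dienyl allyl ether F1. Claisen rearrangement then gives the quaternary aldehyde F2, with allyl anti to the side chain. NaBH4 reduces it to the neopentyl alcohol F3, and VO(acac)2/t-BuOOH epoxidises the ring double bond syn to the CH2OH group to give the epoxy alcohol F4, with the same oxirane configuration as in 5. Dess–Martin periodinane oxidation of F4 comes back to the route at 10.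

Step 11 may oxidise the isopropenyl methyl group instead of the tertiary ring C–H. The fallback sets out from 16 and reaches the same carbinol through the ring A ketone. Ozonolysis (O3 then Me2S) of the isopropenyl group gives the methyl ketone F5. Buffered Baeyer–Villiger oxidation (CF3CO3H, Na2HPO4) gives the acetate F6 with retention, and K2CO3/MeOH gives the secondary alcohol F7. Dess–Martin periodinane gives the ketone F8, and 1,2-addition of CH2=C(CH3)MgBr in the presence of CeCl3 comes back to the route at 17.

Step 19 joins a hindered, alpha-branched trienyllithium to an epoxide flanked by a quaternary centre. The fallback sets out from 17 (as its dialkoxide 32) and from 27, adds only a small vinyl nucleophile, and builds the triene on the core. Treating 27 with n-BuLi then t-BuLi gives the dilithio species F9, which opens 32 under BF3·OEt2 to give the tetrol F10. MnO2 oxidises only its primary allylic alcohol to the enal F11, and Horner–Wadsworth–Emmons olefination with lithiated phosphonate 29 comes back to the route at 33.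

**Further compounds**
F1 | step 4 | allyl dienol ether of 4 (6-[(allyloxy)methylidene]cyclohexene, E/Z mixture) | C=CCOC=C1C(C)=CC[C@H](C(C)=C)[C@H]1CCCO[Si](C)(C)C(C)(C)C
F2 | step 4 | 1-allyl-6-[3-(tert-butyldimethylsilyloxy)propyl]-2-methyl-5-(prop-1-en-2-yl)cyclohex-2-ene-1-carbaldehyde (formyl cis to side chain) | O=C[C@@]1(CC=C)C(C)=CC[C@H](C(C)=C)[C@H]1CCCO[Si](C)(C)C(C)(C)C
F3 | step 4 | primary alcohol from F2 | OC[C@@]1(CC=C)C(C)=CC[C@H](C(C)=C)[C@H]1CCCO[Si](C)(C)C(C)(C)C
F4 | step 4 | epoxy alcohol from F3 (oxirane O cis to CH2OH) | OC[C@@]1(CC=C)[C@@]2(C)O[C@H]2C[C@H](C(C)=C)[C@H]1CCCO[Si](C)(C)C(C)(C)C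
F5 | step 11 | methyl ketone from 16 (acetyl in place of isopropenyl) | [C@H]12O[C@H]1CC[C@@]23[C@@](C)(O)CC[C@H](C(C)=O)[C@H]3CCCO[Si](C)(C)C(C)(C)C
F6 | step 11 | ring A secondary acetate from F5 | [C@H]12O[C@H]1CC[C@@]23[C@@](C)(O)CC[C@H](OC(C)=O)[C@H]3CCCO[Si](C)(C)C(C)(C)C
F7 | step 11 | ring A secondary alcohol from F6 | [C@H]12O[C@H]1CC[C@@]23[C@@](C)(O)CC[C@H](O)[C@H]3CCCO[Si](C)(C)C(C)(C)C
F8 | step 11 | ring A ketone from F7 | [C@H]12O[C@H]1CC[C@@]23[C@@](C)(O)CCC(=O)[C@H]3CCCO[Si](C)(C)C(C)(C)C
F9 | step 19 | dilithio alkoxide–alkenyllithium from 27 | [Li]OC/C=C(/CO[Si](C)(C)C(C)(C)C)[Li]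
F10 | step 19 | tetrol from opening of 32 by F9 (free primary allylic alcohol) | OC/C=C(/CO[Si](C)(C)C(C)(C)C)[C@@H]1CC[C@]2([C@H](CCCO[Si](C)(C)C(C)(C)C)C(O)(C(C)=C)CC[C@]2(C)O)[C@H]1O
F11 | step 19 | enal from F10 | O=C/C=C(/CO[Si](C)(C)C(C)(C)C)[C@@H]1CC[C@]2([C@H](CCCO[Si](C)(C)C(C)(C)C)C(O)(C(C)=C)CC[C@]2(C)O)[C@H]1O
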